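**Retrosynthetic overview**

- The target is read as a tetralin: C1 carries the CH2OAc carbon, C4 the side chain, C6 the CO2H, C8 the OH. The strategy rests on its benzene ring C4a–C5–C6(CO2H)–C7–C8(OH)–C8a, where C5–C8 are a 2-methylfumarate unit and C4a/C4/C11–C15 are (S)-citronellal with the aldehyde carbon as C4a.
- Key disconnection: C4a–C5 and C8–C8a. The arene is annulated onto cyclohexenone 5 with sulfonyl fumarate 10 (Michael addition, Dieckmann closure, sulfinate loss) to give 8-hydroxy-1-tetralone 13.
- Ring order: ring A first (citronellal + methyl vinyl ketone; the catalyst-controlled Michael step sets C4, then aldol condensation), the benzene ring second.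
- Endgame: O-allylation, one-carbon homologation at C1 (methoxymethylene Wittig, hydrolysis), equilibration to the 1,4-trans aldehyde, reduction, saponification, acetylation, Pd(0) deallylation.

Key step: step 5

Remark: ring positions in the text use the tetralin numbering above; compound names use IUPAC numbering, in which these positions are C5, C8, C2 and C4. The phenol is carried as an allyl ether rather than a methyl ether so that the last deprotection is neutral and spares the acetate.

**Route**

Step 1
Reactants: 1 (S)-citronellal; 2 methyl vinyl ketone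
Product: 3 (2S,3S)-3,7-dimethyl-2-(3-oxobutyl)oct-6-enal
Conditions: (S)-2-[methoxy(diphenyl)methyl]pyrrolidine (5 mol%), ethyl 3,4-dihydroxybenzoate (20 mol%), neat, 4 °C
Reagents that add atoms: none
Why: Enamine-catalysed Michael addition in which methyl vinyl ketone attacks the (E)-enamine of 1 on the face away from the CPh2OMe group of the (S)-prolinol ether, so the new aldehyde α-centre (future C4) is set as S under catalyst control beside the untouched citronellal centre (future C11).

Step 2
Reactants: 3 (2S,3S)-3,7-dimethyl-2-(3-oxobutyl)oct-6-enal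
Product: 5 (4S)-4-[(2S)-6-methylhept-5-en-2-yl]cyclohex-2-en-1-one, via aldol adduct 4 (not isolated)
Conditions: LiOH·H2O (0.2 equiv), i-PrOH, rt
Reagents that add atoms: none
Why: Intramolecular aldol condensation (second half of a Robinson annulation) in which only the methyl ketone enolate reaches the aldehyde through a six-membered closure, and mild hydroxide dehydrates aldol 4 to the enone without expected erosion of the γ-stereocentre.

Step 3
Reactants: 6 dimethyl itaconate
Product: 8 dimethyl (2Z)-2-(bromomethyl)but-2-enedioate, via dibromide 7 (not isolated)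
Conditions: Br2, CH2Cl2, 0 °C to reflux; concentrate; Et3N (1.1 equiv), Et2O, 0 °C to rt
Reagents that add atoms: bromine, BrBr
Why: Bromine addition to the 1,1-disubstituted alkene followed by amine-induced dehydrobromination, in which only the C3–H α to an ester is acidic, so HBr is lost toward C3 and the conjugated trans-diester bearing an allylic bromide results.

Step 4
Reactants: 8 dimethyl (2Z)-2-(bromomethyl)but-2-enedioate; 9 sodium benzenesulfinate
Product: 10 dimethyl (2Z)-2-[(phenylsulfonyl)methyl]but-2-enedioate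
Conditions: PhSO2Na (1.1 equiv), DMF, rt
Reagents that add atoms: none
Why: S-alkylation of the sulfinate by an activated allylic bromide (SN2, or SN2′ followed by sulfinate-mediated allylic transposition), which should converge on the conjugated sulfone with the trans-diester geometry as the more stable isomer.

Step 5
Reactants: 5 (4S)-4-[(2S)-6-methylhept-5-en-2-yl]cyclohex-2-en-1-one; 10 dimethyl (2Z)-2-[(phenylsulfonyl)methyl]but-2-enedioate
Product: 13 methyl (8S)-4-hydroxy-8-[(2S)-6-methylhept-5-en-2-yl]-5-oxo-5,6,7,8-tetrahydronaphthalene-2-carboxylate, via Michael adduct 11 (not isolated), via Dieckmann diketone 12 (not isolated)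
Conditions: 10 (1.2 equiv) added to LiHMDS (1.2 equiv), THF, −78 °C; 5 (1.0 equiv), −78 °C to rt; DBU (2 equiv), 50 °C; aq. HCl
Reagents that add atoms: none
Why: Proposed new method: deprotonation of 10 at C5 gives an allyl anion stabilised by the sulfone and the vinylogous C8 ester, which adds through C5 to the enone β-carbon (C4a); the resulting C1/C8a lithium enolate acylates at the C8 ester held cis to C5 by the fumarate geometry (Dieckmann, 6-exo-trig acyl substitution closing the new carbocycle), and the enolised β-diketone 12 then loses the C4a proton and benzenesulfinate (vinylogous E1cB) to give the phenol. The closest known reaction type is the Hauser–Kraus annulation of 3-sulfonylphthalides, together with the related sulfinyl or sulfonyl ortho-toluate naphthol annulation, with enones (Michael addition, Dieckmann closure, loss of the sulfur group), here transferred to an acyclic donor. No new stereocentre survives, since C4a, C5 and C8a become arene carbons, and C4 and C11 should be carried through because the donor anion is preformed and is too weak a base to make the dienolate of 5. The step needs C-attack through C5 rather than C7 and 1,4- rather than 1,2-addition; both alternatives are reversible for this soft delocalised anion, whereas only the C5/1,4 path reaches the irreversible aromatisation. Adducts of the wrong alkene geometry, the proton-transfer resting state at C5 and any five-membered acylation at the C6 ester can revert under the equilibrating conditions and drain through the same aromatic sink.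

Step 6
Reactants: 13 methyl (8S)-4-hydroxy-8-[(2S)-6-methylhept-5-en-2-yl]-5-oxo-5,6,7,8-tetrahydronaphthalene-2-carboxylate
Product: 14 methyl (8S)-8-[(2S)-6-methylhept-5-en-2-yl]-5-oxo-4-(prop-2-en-1-yloxy)-5,6,7,8-tetrahydronaphthalene-2-carboxylate
Conditions: allyl bromide (1.5 equiv), K2CO3 (2 equiv), DMF, 50 °C
Reagents that add atoms: allyl bromide, C=CCBr
Why: Williamson ether synthesis in which carbonate deprotonates the chelated phenol but not the ketone α-position, and the phenoxide is O-alkylated to an ether that is later removable under neutral Pd(0) conditions.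

Step 7
Reactants: 14 methyl (8S)-8-[(2S)-6-methylhept-5-en-2-yl]-5-oxo-4-(prop-2-en-1-yloxy)-5,6,7,8-tetrahydronaphthalene-2-carboxylate
Product: 15 methyl (8S)-5-(methoxymethylidene)-8-[(2S)-6-methylhept-5-en-2-yl]-4-(prop-2-en-1-yloxy)-5,6,7,8-tetrahydronaphthalene-2-carboxylate
Conditions: Ph3P(CH2OMe)Cl (3.0 equiv), KHMDS (2.9 equiv), THF, 0 °C; then 14, 0 °C to rt
Reagents that add atoms: (methoxymethyl)triphenylphosphonium chloride, COC[P+](c1ccccc1)(c1ccccc1)c1ccccc1.[Cl-]
Why: Wittig methoxymethylenation in which the non-stabilised α-methoxy ylide adds to the aryl ketone in preference to the conjugated ester and gives the enol ether as an E/Z mixture that is of no consequence.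

Step 8
Reactants: 15 methyl (8S)-5-(methoxymethylidene)-8-[(2S)-6-methylhept-5-en-2-yl]-4-(prop-2-en-1-yloxy)-5,6,7,8-tetrahydronaphthalene-2-carboxylate
Product: 16 methyl (8S)-5-formyl-8-[(2S)-6-methylhept-5-en-2-yl]-4-(prop-2-en-1-yloxy)-5,6,7,8-tetrahydronaphthalene-2-carboxylate (C5 epimer mixture)
Conditions: 2 M aq. HCl, THF, rt
Reagents that add atoms: water, O
Why: Acid-catalysed enol ether hydrolysis (protonation at C1, hydration of the oxocarbenium ion, loss of methanol) under conditions mild enough to leave the trisubstituted alkene and the allyl ether alone, with C1 formed as an epimer mixture at this stage.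

Step 9
Reactants: 16 methyl (8S)-5-formyl-8-[(2S)-6-methylhept-5-en-2-yl]-4-(prop-2-en-1-yloxy)-5,6,7,8-tetrahydronaphthalene-2-carboxylate (C5 epimer mixture)
Product: 18 methyl (5R,8S)-5-(hydroxymethyl)-8-[(2S)-6-methylhept-5-en-2-yl]-4-(prop-2-en-1-yloxy)-5,6,7,8-tetrahydronaphthalene-2-carboxylate, via trans aldehyde 17 (not isolated)
Conditions: K2CO3 (0.3 equiv), MeOH, rt, argon; then NaBH4, 0 °C
Reagents that add atoms: none
Why: Enolate-mediated epimerisation of the α-aryl aldehyde followed by chemoselective borohydride reduction, in which the peri C8 allyloxy group pushes the C1 formyl group pseudoaxial and the peri C5–H pushes the C4 side chain pseudoaxial, so the 1,4-trans (1R) isomer should dominate at equilibrium and is then fixed as the primary alcohol while the ester is untouched.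

Step 10
Reactants: 18 methyl (5R,8S)-5-(hydroxymethyl)-8-[(2S)-6-methylhept-5-en-2-yl]-4-(prop-2-en-1-yloxy)-5,6,7,8-tetrahydronaphthalene-2-carboxylate
Product: 19 (5R,8S)-5-(hydroxymethyl)-8-[(2S)-6-methylhept-5-en-2-yl]-4-(prop-2-en-1-yloxy)-5,6,7,8-tetrahydronaphthalene-2-carboxylic acid
Conditions: LiOH·H2O (5 equiv), THF/MeOH/H2O, 40 °C; then aq. HCl to pH 3
Reagents that add atoms: lithium hydroxide, [Li+].[OH-]
Why: Saponification of the aryl methyl ester (BAc2) in a molecule whose primary alcohol, allyl aryl ether and benzylic stereocentres are all stable to hydroxide.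

Step 11
Reactants: 19 (5R,8S)-5-(hydroxymethyl)-8-[(2S)-6-methylhept-5-en-2-yl]-4-(prop-2-en-1-yloxy)-5,6,7,8-tetrahydronaphthalene-2-carboxylic acid
Product: 20 (5R,8S)-5-(acetoxymethyl)-8-[(2S)-6-methylhept-5-en-2-yl]-4-(prop-2-en-1-yloxy)-5,6,7,8-tetrahydronaphthalene-2-carboxylic acid
Conditions: Ac2O (2 equiv), pyridine, DMAP (cat.), CH2Cl2, 0 °C to rt; aq. NaHCO3, then acidify
Reagents that add atoms: acetic anhydride, CC(=O)OC(C)=O
Why: Nucleophile-catalysed O-acetylation of the only hydroxyl group, with any mixed anhydride formed at the carboxylic acid hydrolysed in the bicarbonate work-up.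

Step 12
Reactants: 20 (5R,8S)-5-(acetoxymethyl)-8-[(2S)-6-methylhept-5-en-2-yl]-4-(prop-2-en-1-yloxy)-5,6,7,8-tetrahydronaphthalene-2-carboxylic acid
Product: 21 (5R,8S)-5-(acetoxymethyl)-4-hydroxy-8-[(2S)-6-methylhept-5-en-2-yl]-5,6,7,8-tetrahydronaphthalene-2-carboxylic acid
Conditions: Pd(PPh3)4 (5 mol%), morpholine (5 equiv), THF, rt; aq. citric acid
Reagents that add atoms: none
Why: Tsuji–Trost deallylation in which Pd(0) ionises the allyl aryl ether to a π-allyl complex and phenoxide and morpholine traps the allyl unit, under neutral conditions that leave the primary acetate, the acid, the trisubstituted alkene and both ring stereocentres untouched.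

**Compound list**

1 | (S)-citronellal | O=CC[C@@H](C)CCC=C(C)C | starting material
2 | methyl vinyl ketone | CC(=O)C=C | starting material
3 | (2S,3S)-3,7-dimethyl-2-(3-oxobutyl)oct-6-enal | CC(=O)CC[C@@H]([C@@H](C)CCC=C(C)C)C=O | intermediate
4 | (4S)-3-hydroxy-4-[(2S)-6-methylhept-5-en-2-yl]cyclohexan-1-one (carbinol epimers; aldol adduct) | O=C1CC[C@@H]([C@@H](C)CCC=C(C)C)C(O)C1 | intermediate
5 | (4S)-4-[(2S)-6-methylhept-5-en-2-yl]cyclohex-2-en-1-one | O=C1CC[C@@H]([C@@H](C)CCC=C(C)C)C=C1 | intermediate
6 | dimethyl itaconate | COC(=O)CC(=C)C(=O)OC | starting material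
7 | dimethyl 2-bromo-2-(bromomethyl)butanedioate (racemic) | COC(=O)CC(Br)(CBr)C(=O)OC | intermediate
8 | dimethyl (2Z)-2-(bromomethyl)but-2-enedioate (2-(bromomethyl)fumarate) | COC(=O)/C=C(\CBr)C(=O)OC | intermediate
9 | sodium benzenesulfinate | [Na+].[O-]S(=O)c1ccccc1 | starting material
10 | dimethyl (2Z)-2-[(phenylsulfonyl)methyl]but-2-enedioate (2-(phenylsulfonylmethyl)fumarate) | COC(=O)/C=C(\CS(=O)(=O)c1ccccc1)C(=O)OC | intermediate
11 | dimethyl (2Z)-2-{[(2S)-2-[(2S)-6-methylhept-5-en-2-yl]-5-oxocyclohexyl](phenylsulfonyl)methyl}but-2-enedioate (Michael adduct, mixture at the two new centres, present as its lithium enolate) | O=C1CC[C@@H]([C@@H](C)CCC=C(C)C)C(C1)C(S(=O)(=O)c2ccccc2)/C(C(=O)OC)=C\C(=O)OC | intermediate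
12 | methyl (8S)-8-[(2S)-6-methylhept-5-en-2-yl]-4,5-dioxo-1-(phenylsulfonyl)-1,4,4a,5,6,7,8,8a-octahydronaphthalene-2-carboxylate (Dieckmann β-diketone, mixture at C1, C4a and C8a, present as its enolate) | O=C1CC[C@@H]([C@@H](C)CCC=C(C)C)C2C1C(=O)C=C(C(=O)OC)C2S(=O)(=O)c3ccccc3 | intermediate
13 | methyl (8S)-4-hydroxy-8-[(2S)-6-methylhept-5-en-2-yl]-5-oxo-5,6,7,8-tetrahydronaphthalene-2-carboxylate | O=C1CC[C@@H]([C@@H](C)CCC=C(C)C)c2cc(C(=O)OC)cc(O)c21 | intermediate
14 | methyl (8S)-8-[(2S)-6-methylhept-5-en-2-yl]-5-oxo-4-(prop-2-en-1-yloxy)-5,6,7,8-tetrahydronaphthalene-2-carboxylate | O=C1CC[C@@H]([C@@H](C)CCC=C(C)C)c2cc(C(=O)OC)cc(OCC=C)c21 | intermediate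
15 | methyl (8S)-5-(methoxymethylidene)-8-[(2S)-6-methylhept-5-en-2-yl]-4-(prop-2-en-1-yloxy)-5,6,7,8-tetrahydronaphthalene-2-carboxylate (E/Z mixture) | COC=C1CC[C@@H]([C@@H](C)CCC=C(C)C)c2cc(C(=O)OC)cc(OCC=C)c21 | intermediate
16 | methyl (8S)-5-formyl-8-[(2S)-6-methylhept-5-en-2-yl]-4-(prop-2-en-1-yloxy)-5,6,7,8-tetrahydronaphthalene-2-carboxylate (C5 epimer mixture) | O=CC1CC[C@@H]([C@@H](C)CCC=C(C)C)c2cc(C(=O)OC)cc(OCC=C)c21 | intermediate
17 | methyl (5R,8S)-5-formyl-8-[(2S)-6-methylhept-5-en-2-yl]-4-(prop-2-en-1-yloxy)-5,6,7,8-tetrahydronaphthalene-2-carboxylate (1,4-trans) | O=C[C@@H]1CC[C@@H]([C@@H](C)CCC=C(C)C)c2cc(C(=O)OC)cc(OCC=C)c21 | intermediate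
18 | methyl (5R,8S)-5-(hydroxymethyl)-8-[(2S)-6-methylhept-5-en-2-yl]-4-(prop-2-en-1-yloxy)-5,6,7,8-tetrahydronaphthalene-2-carboxylate | OC[C@@H]1CC[C@@H]([C@@H](C)CCC=C(C)C)c2cc(C(=O)OC)cc(OCC=C)c21 | intermediate
19 | (5R,8S)-5-(hydroxymethyl)-8-[(2S)-6-methylhept-5-en-2-yl]-4-(prop-2-en-1-yloxy)-5,6,7,8-tetrahydronaphthalene-2-carboxylic acid | OC[C@@H]1CC[C@@H]([C@@H](C)CCC=C(C)C)c2cc(C(=O)O)cc(OCC=C)c21 | intermediate
20 | (5R,8S)-5-(acetoxymethyl)-8-[(2S)-6-methylhept-5-en-2-yl]-4-(prop-2-en-1-yloxy)-5,6,7,8-tetrahydronaphthalene-2-carboxylic acid | CC(=O)OC[C@@H]1CC[C@@H]([C@@H](C)CCC=C(C)C)c2cc(C(=O)O)cc(OCC=C)c21 | intermediate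
21 | (5R,8S)-5-(acetoxymethyl)-4-hydroxy-8-[(2S)-6-methylhept-5-en-2-yl]-5,6,7,8-tetrahydronaphthalene-2-carboxylic acid | CC(=O)OC[C@@H]1CC[C@@H]([C@@H](C)CCC=C(C)C)c2cc(C(=O)O)cc(O)c21 | target

**Totals**

Total step count: 12. Longest linear sequence: 10 steps (steps 1, 2 and 5–12 from (S)-citronellal; the donor branch, steps 3, 4 and 5–12, is equally long).

**Steps most likely to fail**

Step 5 (the proposed annulation). The hindered β-carbon next to the branched C4 substituent may make the Michael addition slow and reversible. The sequence may also stall at the C5 carbanion resting state, or sulfinate loss from the diketone may be incomplete. The fallback sets out from enone 5 and returns at 13, building the same ring by a Stobbe-type alkylidene-succinate sequence of known reaction types: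
- Conjugate addition of nitromethane (DBU, MeCN) anti to the C4 side chain would give (3R,4S)-3-(nitromethyl)-4-[(2S)-6-methylhept-5-en-2-yl]cyclohexan-1-one F1.
- A reductive Nef reaction (NaOMe, then buffered aqueous TiCl3) would unmask C5 as (1R,2S)-2-[(2S)-6-methylhept-5-en-2-yl]-5-oxocyclohexane-1-carbaldehyde F2.
- Horner–Wadsworth–Emmons olefination of the aldehyde, not the ketone, with trimethyl phosphonosuccinate (LiCl, DBU, MeCN) would give dimethyl (2E)-2-{[(1R,2S)-2-[(2S)-6-methylhept-5-en-2-yl]-5-oxocyclohexyl]methylidene}butanedioate F3, in which C4a and the CH2CO2Me arm are cis.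
- NaOMe in MeOH would close the C8a–C8 bond by Dieckmann acylation to methyl (8S,8aR)-8-[(2S)-6-methylhept-5-en-2-yl]-4,5-dioxo-3,4,4a,5,6,7,8,8a-octahydronaphthalene-2-carboxylate F4.
- DDQ (dioxane, rt) would dehydrogenate this dihydroaromatic β-diketone to 13.

Step 7 (Wittig at the peri-alkoxy tetralone). The basic ylide may enolise the hindered ketone instead of adding, returning starting material. The fallback sets out from 14 and returns at 16. Corey–Chaykovsky addition of the smaller dimethylsulfonium methylide (Me3SI, KHMDS, THF, −10 °C) would give methyl (8S)-8-[(2S)-6-methylhept-5-en-2-yl]-4-(prop-2-en-1-yloxy)-7,8-dihydro-6H-spiro[naphthalene-5,2'-oxirane]-2-carboxylate F5. Lewis-acid Meinwald rearrangement (BF3·OEt2 cat., CH2Cl2, −78 °C) would open it at the benzylic carbon and, by hydride shift, deliver aldehyde 16.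

Step 9 (thermodynamic control of C1). The preference for the 1,4-trans aldehyde at equilibrium may be too small to give useful diastereoselection. The fallback sets out from 16 and returns at 18, replacing thermodynamic control by catalyst control. Asymmetric hydrogenation of the epimerising α-aryl aldehyde under dynamic kinetic resolution (a chiral Ru diphosphine/diamine catalyst, KOt-Bu cat., i-PrOH, H2) would reduce only the C=O group and set C1 by the catalyst enantiomer chosen for the (1R) alcohol. The fallback makes no compound that the list lacks (none F0).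

**Further compounds**

F1 | step 5 | (3R,4S)-3-(nitromethyl)-4-[(2S)-6-methylhept-5-en-2-yl]cyclohexan-1-one | O=C1CC[C@@H]([C@@H](C)CCC=C(C)C)[C@H](C[N+](=O)[O-])C1
F2 | step 5 | (1R,2S)-2-[(2S)-6-methylhept-5-en-2-yl]-5-oxocyclohexane-1-carbaldehyde | O=C1CC[C@@H]([C@@H](C)CCC=C(C)C)[C@H](C=O)C1
F3 | step 5 | dimethyl (2E)-2-{[(1R,2S)-2-[(2S)-6-methylhept-5-en-2-yl]-5-oxocyclohexyl]methylidene}butanedioate | O=C1CC[C@@H]([C@@H](C)CCC=C(C)C)[C@H](/C=C(\CC(=O)OC)C(=O)OC)C1
F4 | step 5 | methyl (8S,8aR)-8-[(2S)-6-methylhept-5-en-2-yl]-4,5-dioxo-3,4,4a,5,6,7,8,8a-octahydronaphthalene-2-carboxylate (C4a unspecified, enolised) | O=C1CC[C@@H]([C@@H](C)CCC=C(C)C)[C@@H]2C=C(C(=O)OC)CC(=O)C12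
F5 | step 7 | methyl (8S)-8-[(2S)-6-methylhept-5-en-2-yl]-4-(prop-2-en-1-yloxy)-7,8-dihydro-6H-spiro[naphthalene-5,2'-oxirane]-2-carboxylate (spiro-centre epimers) | C1OC12CC[C@@H]([C@@H](C)CCC=C(C)C)c3cc(C(=O)OC)cc(OCC=C)c32
F0 | step 9 | none | none
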